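The route disconnects the C2''=C3'' double bond of the side chain inside a temporary seven-membered lactone. C1'' is attached to C8 of ring A, next to O7, and C4'' lies cis to C1'' on the alkene. O7, C4'', C3'', C2'', C1'', C8 and C7 can therefore be tied into one oxepinone ring in which the alkene can only be Z. Ring-closing metathesis of a (2S)-flavanone carrying an allyl group at C8 and a methacrylate ester on O7, with the catechol masked as silyl ethers, forms this bond and fixes its geometry in one operation. Hydride opening of the lactone then releases the phenol and the Z-allylic alcohol.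

Key step: step 9

Remark: side-chain atoms are numbered C1'' (on C8) to C4'' (the oxygen-bearing terminus); compounds 16 and 17 are carried as mixtures of C4 epimers, which is inconsequential because step 12 removes that centre.

Step 1
Reactants: 1 7-hydroxychromone; 2 allyl bromide
Product: 3 7-(allyloxy)chromone
Conditions: K2CO3, acetone, reflux
Reagents that add atoms: none
Why: Williamson O-alkylation of the acidic 7-phenol with a primary allylic bromide should proceed under mild carbonate conditions that leave the pyranone ring intact.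

Step 2
Reactants: 3 7-(allyloxy)chromone
Product: 4 8-allyl-7-hydroxychromone
Conditions: N,N-diethylaniline, 200 °C, argon
Reagents that add atoms: none
Why: Aromatic Claisen rearrangement ([3,3]-sigmatropic shift, then tautomerisation of the dienone); in 7-allyloxy benzopyranones the higher double-bond character of C7-C8 should direct the allyl group to C8 and not to C6.

Step 3
Reactants: 4 8-allyl-7-hydroxychromone
Product: 5 8-allyl-7-(methoxymethoxy)chromone
Conditions: MOMCl, K2CO3, acetone, 0 °C to rt
Reagents that add atoms: chloromethyl methyl ether (MOMCl), COCCl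
Why: O-alkylation to the MOM acetal masks the acidic phenol, whose phenoxide would deactivate the enone and bind the hydroxorhodium catalyst in step 6, with a group that is stable to aqueous rhodium catalysis and is later removed by acid while aryl TIPS ethers stay.

Step 4
Reactants: 6 4-bromocatechol
Product: 7 4-bromo-1,2-bis(triisopropylsilyloxy)benzene
Conditions: TIPSCl, imidazole, DMF, rt to 40 °C
Reagents that add atoms: chlorotriisopropylsilane (TIPSCl), CC(C)[Si](Cl)(C(C)C)C(C)C
Why: Imidazole-promoted silyl ether formation on both phenols gives bulky TIPS ethers that tolerate organolithium reagents, hydride and dilute acid but fall to fluoride, so the catechol can be released under neutral conditions at the end.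

Step 5
Reactants: 7 4-bromo-1,2-bis(triisopropylsilyloxy)benzene
Product: 10 [3,4-bis(triisopropylsilyloxy)phenyl]boronic acid, via aryllithium 8 (not isolated), via lithium aryl(triisopropoxy)borate 9 (not isolated)
Conditions: n-BuLi, THF, -78 °C; B(OiPr)3, -78 °C to rt; aq NH4Cl
Reagents that add atoms: triisopropyl borate, CC(C)OB(OC(C)C)OC(C)C; water, O
Why: Bromine-lithium exchange followed by electrophilic borylation and hydrolysis is the standard route to arylboronic acids, and the lithiated carbon is not ortho to a silyloxy group, so no silyl migration is expected.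

Step 6
Reactants: 5 8-allyl-7-(methoxymethoxy)chromone; 10 [3,4-bis(triisopropylsilyloxy)phenyl]boronic acid
Product: 11 (2S)-8-allyl-7-(methoxymethoxy)-2-[3,4-bis(triisopropylsilyloxy)phenyl]chroman-4-one
Conditions: [Rh(OH)(L)]2 (2 mol%), L = (S)-MeO-F12-BIPHEP [(S)-6,6'-dimethoxy-2,2'-bis{bis(3,4,5-trifluorophenyl)phosphino}biphenyl], toluene/H2O (10:1), 40 °C
Reagents that add atoms: none
Why: Rhodium-catalysed asymmetric 1,4-addition of an arylboronic acid to a chromone (Hayashi-Miyaura reaction): the aryl-rhodium species formed by transmetalation inserts the C2=C3 bond inside the chiral pocket of the electron-poor biaryl bisphosphine and water protonates the rhodium enolate, the (S)-ligand being expected to place the aryl group on the C2 face that gives the 2S centre by analogy with its sense of induction on cyclic enones (to be confirmed by chiroptical comparison, the antipodal ligand being equally available), while an aryl-rhodium species, unlike a cationic aryl-palladium one, should not insert the unactivated allyl alkene.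

Step 7
Reactants: 11 (2S)-8-allyl-7-(methoxymethoxy)-2-[3,4-bis(triisopropylsilyloxy)phenyl]chroman-4-one
Product: 12 (2S)-8-allyl-7-hydroxy-2-[3,4-bis(triisopropylsilyloxy)phenyl]chroman-4-one
Conditions: HCl (1 M in MeOH), THF, 40 °C
Reagents that add atoms: none
Why: Acid-catalysed acetal cleavage (transacetalisation to methanol) should remove the MOM group, while aryl TIPS ethers (the most acid-stable of the common phenol silyl ethers), the terminal alkene and the C2 centre tolerate dilute methanolic acid.

Step 8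
Reactants: 12 (2S)-8-allyl-7-hydroxy-2-[3,4-bis(triisopropylsilyloxy)phenyl]chroman-4-one; 13 methacryloyl chloride
Product: 14 (2S)-8-allyl-7-(methacryloyloxy)-2-[3,4-bis(triisopropylsilyloxy)phenyl]chroman-4-one
Conditions: Et3N, DMAP (cat.), CH2Cl2, 0 °C
Reagents that add atoms: none
Why: Nucleophilic acyl substitution of the acid chloride by the phenol under DMAP catalysis, in a cold and weakly basic medium that should not enolise the flavanone or open its pyranone ring.

Step 9
Reactants: 14 (2S)-8-allyl-7-(methacryloyloxy)-2-[3,4-bis(triisopropylsilyloxy)phenyl]chroman-4-one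
Product: 15 (2S)-flavanone fused at O7/C8 with a Z-configured 3-methyl-1-benzoxepin-2(5H)-one lactone ring (catechol as bis-TIPS ether)
Conditions: second-generation Hoveyda-Grubbs catalyst RuCl2(H2IMes)(=CH-C6H4-2-OiPr) (5-10 mol%), 1,4-benzoquinone (20 mol%), toluene (2 mM), 40-60 °C, argon sparge
Reagents that add atoms: none
Why: Ring-closing olefin metathesis: the ruthenium alkylidene initiates on the monosubstituted C8 allyl alkene, the alkylidene at C2'' adds across the tethered methacrylate C=C by [2+2] cycloaddition, and cycloreversion of the ruthenacyclobutane forms C2''=C3'' with overall loss of ethene. The closest known reaction type is the metathesis of acrylate and methacrylate esters of 2-allylphenols and of unsaturated alcohols to α,β-unsaturated lactones. The only ring formed is the seven-membered oxepinone (O7, C4'', C3'', C2'', C1'', C8, C7), which closes by this intramolecular metathesis on the cisoid ester rotamer, and no stereocentre is created. The selectivity needed is the alkene geometry, and the ring itself secures it, because a seven-membered lactone cannot hold an E double bond, so C4'' must end cis to C1''. Dimerisation of the allyl group by cross-metathesis should be held back by high dilution, and migration of the allyl double bond into conjugation (the path to a coumarin) by 1,4-benzoquinone as a scavenger of ruthenium hydrides and by the moderate temperature. The C2 centre, the ketone and the aryl silyl ethers should be inert to the catalyst.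

Step 10
Reactants: 15 (2S)-flavanone fused at O7/C8 with a Z-configured 3-methyl-1-benzoxepin-2(5H)-one lactone ring
Product: 16 (2S,4RS)-2-[3,4-bis(triisopropylsilyloxy)phenyl]-8-[(2Z)-4-hydroxy-3-methylbut-2-en-1-yl]chromane-4,7-diol
Conditions: i-Bu2AlH (6 equiv), CH2Cl2, -78 to -40 °C; aq KNaC4H4O6
Reagents that add atoms: none
Why: Hydride reduction: the aryl ester lactone should be reduced through its lactol aluminate, which expels the C7 phenoxide to give the Z-enal and is then reduced 1,2 to the allylic alcohol without change of alkene geometry, the C4 ketone being reduced as well (accepted and corrected in step 12), while aryl TIPS ethers tolerate the reagent at low temperature.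

Step 11
Reactants: 16 (2S,4RS)-2-[3,4-bis(triisopropylsilyloxy)phenyl]-8-[(2Z)-4-hydroxy-3-methylbut-2-en-1-yl]chromane-4,7-diol
Product: 17 (2S,4RS)-7-(tert-butyldimethylsilyloxy)-8-[(2Z)-4-(tert-butyldimethylsilyloxy)-3-methylbut-2-en-1-yl]-2-[3,4-bis(triisopropylsilyloxy)phenyl]chroman-4-ol
Conditions: TBSCl (2.3 equiv), imidazole, CH2Cl2, 0 °C
Reagents that add atoms: tert-butylchlorodimethylsilane (TBSCl), CC(C)(C)[Si](C)(C)Cl
Why: Chemoselective silyl ether formation: the phenol and the primary allylic alcohol should react with TBSCl/imidazole far faster than the hindered secondary benzylic C4 alcohol, which alone stays free for oxidation.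

Step 12
Reactants: 17 (2S,4RS)-7-(tert-butyldimethylsilyloxy)-8-[(2Z)-4-(tert-butyldimethylsilyloxy)-3-methylbut-2-en-1-yl]-2-[3,4-bis(triisopropylsilyloxy)phenyl]chroman-4-ol
Product: 18 (2S)-7-(tert-butyldimethylsilyloxy)-8-[(2Z)-4-(tert-butyldimethylsilyloxy)-3-methylbut-2-en-1-yl]-2-[3,4-bis(triisopropylsilyloxy)phenyl]chroman-4-one
Conditions: Dess-Martin periodinane, pyridine, CH2Cl2, 0 °C to rt
Reagents that add atoms: none
Why: Dess-Martin oxidation of the secondary benzylic alcohol under buffered, non-basic conditions should converge both C4 epimers on the flavanone without touching C2, the Z alkene or the silyl ethers.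

Step 13
Reactants: 18 (2S)-7-(tert-butyldimethylsilyloxy)-8-[(2Z)-4-(tert-butyldimethylsilyloxy)-3-methylbut-2-en-1-yl]-2-[3,4-bis(triisopropylsilyloxy)phenyl]chroman-4-one
Product: 19 (2S)-2-(3,4-dihydroxyphenyl)-7-hydroxy-8-[(2Z)-4-hydroxy-3-methylbut-2-en-1-yl]chroman-4-one (target)
Conditions: Bu4NF/AcOH (1:1, excess), THF, 0 °C to rt, argon
Reagents that add atoms: none
Why: Fluoride-mediated desilylation of all four silyl ethers; the acetic acid buffer keeps the medium near neutral, so that phenoxide-triggered opening of the flavanone ring (which would racemise C2) and ionisation of the Z-allylic alcohol should not occur.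

Compound list

1 | 7-hydroxychromone (7-hydroxy-4H-chromen-4-one) | O=c1ccoc2cc(O)ccc12 | starting material
2 | allyl bromide (3-bromoprop-1-ene) | C=CCBr | starting material
3 | 7-(allyloxy)chromone | C=CCOc1ccc2c(c1)occc2=O | intermediate
4 | 8-allyl-7-hydroxychromone | C=CCc1c(O)ccc2c1occc2=O | intermediate
5 | 8-allyl-7-(methoxymethoxy)chromone | C=CCc1c(OCOC)ccc2c1occc2=O | intermediate
6 | 4-bromocatechol (4-bromobenzene-1,2-diol) | Oc1ccc(Br)cc1O | starting material
7 | 4-bromo-1,2-bis(triisopropylsilyloxy)benzene | CC(C)[Si](Oc1ccc(Br)cc1O[Si](C(C)C)(C(C)C)C(C)C)(C(C)C)C(C)C | intermediate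
8 | [3,4-bis(triisopropylsilyloxy)phenyl]lithium | [Li]c1ccc(O[Si](C(C)C)(C(C)C)C(C)C)c(O[Si](C(C)C)(C(C)C)C(C)C)c1 | intermediate
9 | lithium triisopropoxy[3,4-bis(triisopropylsilyloxy)phenyl]borate | [Li+].CC(C)O[B-](OC(C)C)(OC(C)C)c1ccc(O[Si](C(C)C)(C(C)C)C(C)C)c(O[Si](C(C)C)(C(C)C)C(C)C)c1 | intermediate
10 | [3,4-bis(triisopropylsilyloxy)phenyl]boronic acid | OB(O)c1ccc(O[Si](C(C)C)(C(C)C)C(C)C)c(O[Si](C(C)C)(C(C)C)C(C)C)c1 | intermediate
11 | (2S)-8-allyl-7-(methoxymethoxy)-2-[3,4-bis(triisopropylsilyloxy)phenyl]chroman-4-one | C=CCc1c(OCOC)ccc2c1O[C@H](c1ccc(O[Si](C(C)C)(C(C)C)C(C)C)c(O[Si](C(C)C)(C(C)C)C(C)C)c1)CC2=O | intermediate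
12 | (2S)-8-allyl-7-hydroxy-2-[3,4-bis(triisopropylsilyloxy)phenyl]chroman-4-one | C=CCc1c(O)ccc2c1O[C@H](c1ccc(O[Si](C(C)C)(C(C)C)C(C)C)c(O[Si](C(C)C)(C(C)C)C(C)C)c1)CC2=O | intermediate
13 | methacryloyl chloride (2-methylprop-2-enoyl chloride) | C=C(C)C(=O)Cl | starting material
14 | (2S)-8-allyl-4-oxo-2-[3,4-bis(triisopropylsilyloxy)phenyl]chroman-7-yl 2-methylprop-2-enoate (metathesis precursor) | C=CCc1c(OC(=O)C(C)=C)ccc2c1O[C@H](c1ccc(O[Si](C(C)C)(C(C)C)C(C)C)c(O[Si](C(C)C)(C(C)C)C(C)C)c1)CC2=O | intermediate
15 | (2S)-2-[3,4-bis(triisopropylsilyloxy)phenyl]flavanone fused at O7/C8 with a (Z)-3-methyl-1-benzoxepin-2(5H)-one lactone ring, O7-C(=O)-C(CH3)=CH-CH2-C8 (metathesis product) | C/C1=C/Cc2c(OC1=O)ccc1c2O[C@H](c2ccc(O[Si](C(C)C)(C(C)C)C(C)C)c(O[Si](C(C)C)(C(C)C)C(C)C)c2)CC1=O | intermediate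
16 | (2S,4RS)-2-[3,4-bis(triisopropylsilyloxy)phenyl]-8-[(2Z)-4-hydroxy-3-methylbut-2-en-1-yl]chromane-4,7-diol | C/C(=C/Cc1c(O)ccc2c1O[C@H](c1ccc(O[Si](C(C)C)(C(C)C)C(C)C)c(O[Si](C(C)C)(C(C)C)C(C)C)c1)CC2O)CO | intermediate
17 | (2S,4RS)-7-(tert-butyldimethylsilyloxy)-8-[(2Z)-4-(tert-butyldimethylsilyloxy)-3-methylbut-2-en-1-yl]-2-[3,4-bis(triisopropylsilyloxy)phenyl]chroman-4-ol | C/C(=C/Cc1c(O[Si](C)(C)C(C)(C)C)ccc2c1O[C@H](c1ccc(O[Si](C(C)C)(C(C)C)C(C)C)c(O[Si](C(C)C)(C(C)C)C(C)C)c1)CC2O)CO[Si](C)(C)C(C)(C)C | intermediate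
18 | (2S)-7-(tert-butyldimethylsilyloxy)-8-[(2Z)-4-(tert-butyldimethylsilyloxy)-3-methylbut-2-en-1-yl]-2-[3,4-bis(triisopropylsilyloxy)phenyl]chroman-4-one | C/C(=C/Cc1c(O[Si](C)(C)C(C)(C)C)ccc2c1O[C@H](c1ccc(O[Si](C(C)C)(C(C)C)C(C)C)c(O[Si](C(C)C)(C(C)C)C(C)C)c1)CC2=O)CO[Si](C)(C)C(C)(C)C | intermediate
19 | (2S)-2-(3,4-dihydroxyphenyl)-7-hydroxy-8-[(2Z)-4-hydroxy-3-methylbut-2-en-1-yl]chroman-4-one | C/C(=C/Cc1c(O)ccc2c1O[C@H](c1ccc(O)c(O)c1)CC2=O)CO | target

Total step count: 13.
Longest linear sequence: 11 steps (steps 1, 2, 3, 6, 7, 8, 9, 10, 11, 12, 13 from 7-hydroxychromone). Steps 4 and 5 make the boronic acid branch that joins in step 6.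

Steps most likely to fail

Step 9. The 1,1-disubstituted, electron-poor methacrylate alkene may be engaged so slowly that catalyst decay, dimerisation of the allyl group or hydride-induced migration of the allyl double bond overtakes ring closure. The fallback closes the same ring by an intramolecular Horner-Wadsworth-Emmons olefination, in which the seven-membered ring again allows only the Z alkene. It sets out from phenol 12, which is esterified with 2-(diethoxyphosphoryl)propanoic acid (EDC·HCl, DMAP, CH2Cl2) to give (2S)-8-allyl-7-[2-(diethoxyphosphoryl)propanoyloxy]-2-[3,4-bis(triisopropylsilyloxy)phenyl]chroman-4-one F1. Lemieux-Johnson cleavage of the allyl alkene (OsO4 cat., NaIO4, 2,6-lutidine, dioxane/H2O) should give the arylacetaldehyde (2S)-7-[2-(diethoxyphosphoryl)propanoyloxy]-8-(2-oxoethyl)-2-[3,4-bis(triisopropylsilyloxy)phenyl]chroman-4-one F2. Olefination under LiCl/i-Pr2NEt in MeCN at high dilution should close the lactone and bring the route back at compound 15.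

Step 6. The electron-rich 7-alkoxychromone may convert slowly, the rhodium enolate may open the pyranone ring by loss of the O1 phenoxide, or facial selectivity may be insufficient. The fallback replaces asymmetric catalysis by resolution. It sets out from 5 and 10, which are joined with an achiral catalyst ([Rh(OH)(cod)]2, dioxane/H2O) to give racemic 8-allyl-7-(methoxymethoxy)-2-[3,4-bis(triisopropylsilyloxy)phenyl]chroman-4-one F3. Preparative chromatography on a polysaccharide chiral stationary phase separates the enantiomers and returns the route at compound 11. The unwanted (2R)-8-allyl-7-(methoxymethoxy)-2-[3,4-bis(triisopropylsilyloxy)phenyl]chroman-4-one F4 can be re-equilibrated to F3 with a catalytic amine base and resubmitted.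

Step 10. Exhaustive reduction leaves a free phenol para to the new benzylic C4 hydroxyl, so loss of that hydroxyl by quinone-methide ionisation on work-up or on silica, or partial conjugate reduction of the unsaturated lactone, may erode the material. The fallback masks O7 before any hydride is used. It sets out from lactone 15, which is opened by methanolysis (MeOH, cat. Et3N, 0 °C to rt) to methyl (2Z)-4-{(2S)-7-hydroxy-4-oxo-2-[3,4-bis(triisopropylsilyloxy)phenyl]chroman-8-yl}-2-methylbut-2-enoate F5. The phenol is silylated (TBSCl, imidazole, CH2Cl2) to methyl (2Z)-4-{(2S)-7-(tert-butyldimethylsilyloxy)-4-oxo-2-[3,4-bis(triisopropylsilyloxy)phenyl]chroman-8-yl}-2-methylbut-2-enoate F6. Reduction with i-Bu2AlH (CH2Cl2, -78 °C) should give (2S,4RS)-7-(tert-butyldimethylsilyloxy)-8-[(2Z)-4-hydroxy-3-methylbut-2-en-1-yl]-2-[3,4-bis(triisopropylsilyloxy)phenyl]chroman-4-ol F7, whose C4 hydroxyl sits para to a silyl ether and not to a free phenol. Selective silylation of the primary alcohol (TBSCl, imidazole, 0 °C) brings the route back at compound 17.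

Further compounds

F1 | step 9 | (2S)-8-allyl-7-[2-(diethoxyphosphoryl)propanoyloxy]-2-[3,4-bis(triisopropylsilyloxy)phenyl]chroman-4-one (epimers at the phosphonate carbon) | C=CCc1c(OC(=O)C(C)P(=O)(OCC)OCC)ccc2c1O[C@H](c1ccc(O[Si](C(C)C)(C(C)C)C(C)C)c(O[Si](C(C)C)(C(C)C)C(C)C)c1)CC2=O
F2 | step 9 | (2S)-7-[2-(diethoxyphosphoryl)propanoyloxy]-8-(2-oxoethyl)-2-[3,4-bis(triisopropylsilyloxy)phenyl]chroman-4-one | O=CCc1c(OC(=O)C(C)P(=O)(OCC)OCC)ccc2c1O[C@H](c1ccc(O[Si](C(C)C)(C(C)C)C(C)C)c(O[Si](C(C)C)(C(C)C)C(C)C)c1)CC2=O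
F3 | step 6 | racemic 8-allyl-7-(methoxymethoxy)-2-[3,4-bis(triisopropylsilyloxy)phenyl]chroman-4-one | C=CCc1c(OCOC)ccc2c1OC(c1ccc(O[Si](C(C)C)(C(C)C)C(C)C)c(O[Si](C(C)C)(C(C)C)C(C)C)c1)CC2=O
F4 | step 6 | (2R)-8-allyl-7-(methoxymethoxy)-2-[3,4-bis(triisopropylsilyloxy)phenyl]chroman-4-one | C=CCc1c(OCOC)ccc2c1O[C@@H](c1ccc(O[Si](C(C)C)(C(C)C)C(C)C)c(O[Si](C(C)C)(C(C)C)C(C)C)c1)CC2=O
F5 | step 10 | methyl (2Z)-4-{(2S)-7-hydroxy-4-oxo-2-[3,4-bis(triisopropylsilyloxy)phenyl]chroman-8-yl}-2-methylbut-2-enoate | COC(=O)/C(C)=C\Cc1c(O)ccc2c1O[C@H](c1ccc(O[Si](C(C)C)(C(C)C)C(C)C)c(O[Si](C(C)C)(C(C)C)C(C)C)c1)CC2=O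
F6 | step 10 | methyl (2Z)-4-{(2S)-7-(tert-butyldimethylsilyloxy)-4-oxo-2-[3,4-bis(triisopropylsilyloxy)phenyl]chroman-8-yl}-2-methylbut-2-enoate | COC(=O)/C(C)=C\Cc1c(O[Si](C)(C)C(C)(C)C)ccc2c1O[C@H](c1ccc(O[Si](C(C)C)(C(C)C)C(C)C)c(O[Si](C(C)C)(C(C)C)C(C)C)c1)CC2=O
F7 | step 10 | (2S,4RS)-7-(tert-butyldimethylsilyloxy)-8-[(2Z)-4-hydroxy-3-methylbut-2-en-1-yl]-2-[3,4-bis(triisopropylsilyloxy)phenyl]chroman-4-ol | C/C(=C/Cc1c(O[Si](C)(C)C(C)(C)C)ccc2c1O[C@H](c1ccc(O[Si](C(C)C)(C(C)C)C(C)C)c(O[Si](C(C)C)(C(C)C)C(C)C)c1)CC2O)CO
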